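Everything rests on cutting ring B (C9–C12, C19, C20) at C11–C12 and C19–C20. Two 1,4 relationships allow this cut. C9, the anchor of ring C, lies para to the quaternary C12 in ring B. Ring A is functionalised at C14 and C17. Together these are the footprint that a 2-substituted butadiene leaves on the methylated C=C bond of a p-benzoquinone. One chelation-controlled, BINOL–titanium-catalysed [4+2] cycloaddition closes ring B, forms both bonds and fixes C12. Its precursor is an enantiopure 2-(cyclopentyl)butadiene from (+)-borneol that already holds C4–Br, O6 (silyl ether) and quaternary C7. Its partner is 2-methoxy-6-methyl-1,4-benzoquinone, whose methoxy group later leaves by elimination.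

Key step: step 13

Conventions: carbons are numbered C1–C20 in the order written in the target SMILES. Borneol-derived atoms carry these numbers from the start (bornane C1, C2, C3, C4, C5, C6, C7 = C7, C6, C5, C4, C10, C9, C2). In the decalin, β is the face carrying the C13 methyl group and α is the opposite face.

Remark on the target:
- C13 and the C19 hydroxyl are anti (trans-decalin), whereas a quinone cycloadduct is cis-fused. C19 is therefore flattened on purpose (step 15) and rebuilt (step 18).
- Br4, O6 and C9 are all cis on ring C. The C4–C10 bond of borneol must therefore be replaced by bromine with overall retention (steps 3–7).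

Assumption: the BINOL enantiomer is taken to be the one whose titanium chelate exposes the quinone face that leads to the 12S adduct. The sense of induction is ligand-controlled, so this enantiomer is assigned by a test reaction.

Step 1
Reactants: 1 (+)-borneol
Product: 2 (+)-bornyl acetate
Conditions: Ac2O, pyridine, DMAP (cat.), CH2Cl2, rt
Reagents that add atoms: acetic anhydride, CC(=O)OC(C)=O
Why: Standard DMAP-catalysed esterification masks the endo hydroxyl that becomes O6 and is needed for the chromic acid step, and no stereocentre is touched.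

Step 2
Reactants: 2 (+)-bornyl acetate
Product: 3 5-oxobornyl acetate (ketone at C10)
Conditions: CrO3, AcOH–Ac2O, rt → 40 °C
Reagents that add atoms: chromium trioxide, O=[Cr](=O)=O
Why: Remote C–H oxidation of bornyl acetate with chromic anhydride is a classical reaction of this very substrate, in which the acetoxy group deactivates the nearer methylenes and the exposed C10 methylene (bornane C5) is taken to the ketone.

Step 3
Reactants: 3 5-oxobornyl acetate
Product: 4 acetoxy δ-lactone (6-acetoxy-5,8,8-trimethyl-2-oxabicyclo[3.2.1]octan-3-one)
Conditions: mCPBA, CH2Cl2, rt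
Reagents that add atoms: 3-chloroperbenzoic acid, OOC(=O)c1cccc(Cl)c1
Why: Baeyer–Villiger oxidation of a strained norbornanone-type ketone, in which the methine bridgehead C4 migrates in preference to the C9 methylene and does so with retention, so the new C4–O bond lies on the ring C face that carries C9.

Step 4
Reactants: 4 acetoxy δ-lactone
Product: 6 hydroxy γ-lactone (5-hydroxy-3a,4,4-trimethylhexahydrocyclopenta[b]furan-2-one; 4-OH and O6 and C9 all cis), via hydroxy δ-lactone 5 (not isolated)
Conditions: K2CO3 (0.2 equiv), MeOH, rt
Reagents that add atoms: none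
Why: Base-catalysed transesterification removes the acetate, and the freed O6 alkoxide, cis and vicinal to the acetic acid arm, attacks the bridged lactone (translactonisation) to give the less strained cis-fused γ-lactone, which liberates the C4 hydroxyl selectively and ties up O6 and C10 in one ring.

Step 5
Reactants: 6 hydroxy γ-lactone
Product: 7 keto γ-lactone (C4 ketone)
Conditions: Dess–Martin periodinane, CH2Cl2, rt
Reagents that add atoms: none
Why: Dess–Martin oxidation is neutral and fast, which matters because the product is a β-acyloxy ketone that a basic oxidant could push into E1cB elimination.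

Step 6
Reactants: 7 keto γ-lactone
Product: 9 bromoalkene γ-lactone (C4(Br)=C5), via N-silyl hydrazone 8 (not isolated)
Conditions: TBSNHNHTBS, Sc(OTf)3 (1 mol%), CHCl3, rt → 50 °C, evaporate; added to Br2, 2-tert-butyl-1,1,3,3-tetramethylguanidine (BTMG), CH2Cl2, 0 °C
Reagents that add atoms: bromine, BrBr
Why: Lewis-acid-catalysed condensation with the bis-silyl hydrazine forms the hydrazone without free hydrazine (so the lactone is safe), and the Barton vinyl halide synthesis (oxidation to the diazo compound, bromination, loss of N2 and of a proton) can place the double bond only toward C5 because C2 is quaternary.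

Step 7
Reactants: 9 bromoalkene γ-lactone
Product: 10 bromo γ-lactone (Br4 and O6 and C9 all cis)
Conditions: Co(acac)2 (25 mol%), t-BuOOH (25 mol%), Et3SiH, 1,4-cyclohexadiene, n-PrOH, rt, Ar
Reagents that add atoms: none
Why: Cobalt-hydride hydrogen-atom-transfer hydrogenation of an alkenyl halide to the alkyl halide, in which H adds to C5 and the C4 α-bromo radical abstracts hydrogen from cyclohexadiene on the convex face of the cis-bicyclo[3.3.0] lactone (the face of C8 and H6), so bromine ends on the concave face cis to O6 and C9 (4R) without C–Br hydrogenolysis.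

Step 8
Reactants: 10 bromo γ-lactone
Product: 13 α-methylene bromo lactone (C9=C20), via Mannich base 11 (not isolated), via ammonium iodide 12 (not isolated)
Conditions: LiN(i-Pr)2, THF, −78 °C; CH2=NMe2+ I−, −78 °C → rt; MeI, rt; DBU, CH2Cl2, rt
Reagents that add atoms: Eschenmoser's salt, C=[N+](C)C.[I-]
Why: Enolisation at the only acidic CH2 (C9), Mannich reaction with Eschenmoser's salt, exhaustive methylation and E1cB loss of trimethylamine form the standard α-methylenation of γ-butyrolactones and bring in C20, while the neopentyl bromide is inert to the amide base at −78 °C.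

Step 9
Reactants: 13 α-methylene bromo lactone
Product: 14 α-methylene lactol (anomer mixture)
Conditions: i-Bu2AlH (1.1 equiv), CH2Cl2, −78 °C
Reagents that add atoms: none
Why: Partial reduction of a lactone with one equivalent of the aluminium hydride stops at the tetrahedral aluminium hemiacetal, and 1,2-attack is normal for α-methylene lactones at low temperature.

Step 10
Reactants: 14 α-methylene lactol
Product: 15 dienol (2-(ring C)buta-1,3-diene with free 6-OH)
Conditions: Ph3PCH3Br, KOt-Bu, THF, 0 °C → rt
Reagents that add atoms: methyltriphenylphosphonium bromide, C[P+](c1ccccc1)(c1ccccc1)c1ccccc1.[Br-]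
Why: Wittig methylenation, in which the basic ylide opens the lactol to the 2-substituted acrolein alkoxide and turns its aldehyde carbon C10 into the C10=C11 vinyl group, while the neopentyl secondary bromide resists E2 at or below room temperature.

Step 11
Reactants: 15 dienol
Product: 16 2-(ring C)buta-1,3-diene 6-O-TBS ether
Conditions: TBSOTf, 2,6-lutidine, CH2Cl2, 0 °C
Reagents that add atoms: tert-butyldimethylsilyl triflate, CC(C)(C)[Si](C)(C)OS(=O)(=O)C(F)(F)F
Why: Silylation with the triflate and 2,6-lutidine is the usual way to protect a hindered neopentyl secondary alcohol, and it removes the only protic, titanium-binding group before the cycloaddition.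

Step 12
Reactants: 17 2-methoxy-6-methylphenol
Product: 18 2-methoxy-6-methyl-1,4-benzoquinone
Conditions: Co(salen) (5 mol%), O2 (1 atm), DMF, rt
Reagents that add atoms: dioxygen, O=O
Why: Cobalt–salen-catalysed aerobic phenol oxidation delivers oxygen to the free para position of a 2,6-disubstituted phenol and gives the p-quinone, as known for the 6-alkyl homologues of this phenol.

Step 13
Reactants: 16 2-(ring C)buta-1,3-diene 6-O-TBS ether; 18 2-methoxy-6-methyl-1,4-benzoquinone
Product: 19 cis-fused methoxy ene-dione adduct (12S,19R)
Conditions: BINOL (30 mol%, enantiomer chosen for the 12S adduct), TiCl2(Oi-Pr)2 (30 mol%), 4 Å MS, CH2Cl2–toluene, −30 °C → rt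
Reagents that add atoms: none
Why: The reaction is a concerted, asynchronous, suprafacial [4+2] cycloaddition in which titanium binds the C14 carbonyl oxygen and the neighbouring methoxy oxygen as a five-membered chelate and so lowers the LUMO of the C12=C19 bond. The closest known reaction type is the chelating-Lewis-acid (BINOL–titanium) catalysed Diels–Alder addition of 2-alkylbutadienes to the methyl-substituted bond of methoxy(methyl)benzoquinones. Ring B closes as a six-membered carbocycle by intermolecular cycloaddition, with C11–C12 and C19–C20 forming on one quinone face so that C13 and H19 are cis. C12 (S) is set by the ligand-defined quinone face because ring C is too far from the reacting termini to discriminate, and C19 (R) follows from suprafaciality and is rebuilt later anyway. Site selectivity comes from the methoxy group, which deactivates C15=C16, and regioselectivity from pairing the larger HOMO coefficient at C20 with C19, the β-carbon of the chelated C14 carbonyl, whereas a monodentate acid is avoided since it would bind the more basic vinylogous-ester oxygen at C17 and reverse the orientation. Steric pressure from the fully substituted C7 raises the s-cis population of the diene, and no endo/exo question arises because both diene termini are CH2.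

Step 14
Reactants: 19 cis-fused methoxy ene-dione adduct
Product: 21 15-ene-14,17-dione (methoxy-free ene-dione; C19 epimerisable), via methoxy dione 20 (not isolated)
Conditions: Zn, AcOH–CH2Cl2, 0 °C → rt, filter, evaporate; DBU (0.2 equiv), CH2Cl2, rt, Ar
Reagents that add atoms: none
Why: Zinc in acetic acid performs the usual two-electron conjugate reduction of an ene-dione, and the resulting 15-methoxy dione loses methanol by base-catalysed E1cB elimination through the C17 enolate, so the regiocontrol group leaves without a trace and an ene-dione returns whose only enolisable hydrogen is H19.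

Step 15
Reactants: 21 15-ene-14,17-dione
Product: 22 17-triethylsilyloxy-15,17(19)-dien-14-one
Conditions: TESOTf, Et3N, CH2Cl2, −78 → 0 °C
Reagents that add atoms: triethylsilyl triflate, CC[Si](CC)(CC)OS(=O)(=O)C(F)(F)F
Why: Soft enolisation with silyl triflate and amine is regiospecific here because H19 is the only α-hydrogen of the ene-dione, so the C17=C19 enol ether forms as a single regioisomer and the cis ring-fusion centre is erased.

Step 16
Reactants: 22 17-triethylsilyloxy-15,17(19)-dien-14-one
Product: 23 17-triethylsilyloxy-17(19)-en-14-one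
Conditions: H2 (1 atm), RhCl(PPh3)3 (10 mol%), benzene, rt
Reagents that add atoms: none
Why: Homogeneous hydrogenation with this rhodium complex discriminates by substitution, so only the cis-disubstituted C15=C16 bond is saturated (as in the known selective saturation of the disubstituted bond of steroidal dienones), while the trisubstituted C9=C10 bond, the tetrasubstituted enol ether and the C–Br bond stay intact.

Step 17
Reactants: 23 17-triethylsilyloxy-17(19)-en-14-one
Product: 24 14β-alcohol (14S) of the silyl enol ether
Conditions: NaBH4, MeOH–THF, 0 °C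
Reagents that add atoms: none
Why: Borohydride reduction of the only ketone, with hydride arriving anti to the pseudoaxial C13 methyl group (the new centre is inconsequential since it is re-oxidised in step 21), takes C14 out of play so that C17 is the sole carbonyl in steps 18 and 19, gives ring A a true half-chair, and removes any retro-aldol pathway once O19 is in place.

Step 18
Reactants: 24 14β-alcohol of the silyl enol ether
Product: 26 14β,19α-dihydroxy-17-ketone (trans-fused), via silyloxy epoxide 25 (not isolated)
Conditions: dimethyldioxirane (1.0 equiv), acetone–CH2Cl2, −78 → −40 °C; then aq. HCl (cat.), THF, 0 °C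
Reagents that add atoms: dimethyldioxirane, CC1(C)OO1
Why: Rubottom oxidation, in which the tetrasubstituted silyl enol ether is by far the most electron-rich alkene and is attacked from the α face because the pseudoaxial C13 methyl group screens the β face (the sense known for 10-methyl-1(9)-octalins and Δ5-steroids), and mild acid collapses the silyloxy epoxide to the 19α-hydroxy ketone, making the ring fusion trans (19R).

Step 19
Reactants: 26 14β,19α-dihydroxy-17-ketone
Product: 27 14β,17β,19α-triol (C18 methyl α, equatorial)
Conditions: MeMgBr (6 equiv), THF, −78 → 0 °C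
Reagents that add atoms: methylmagnesium bromide, C[Mg]Br
Why: Grignard addition to the only carbonyl group, in which the axial β trajectory at C17 is blocked by the syn-axial C13 methyl group, so methyl enters equatorially from the α face and the new hydroxyl is axial and β (17R), trans-diaxial to O19.

Step 20
Reactants: 27 14β,17β,19α-triol
Product: 29 9α,14β,17β,19α-tetraol, via hydroperoxide 28 (not isolated)
Conditions: Mn(dpm)3 (20 mol%), PhSiH3, O2 (1 atm), i-PrOH–CH2Cl2, 0 °C → rt; then PPh3
Reagents that add atoms: dioxygen, O=O
Why: Mukaiyama hydration, in which hydrogen-atom transfer to C10 gives the tertiary C9 radical that, in the now rigid trans-decalin, keeps the very large ring C substituent equatorial and is trapped by O2 along the axial α direction (9R), syn to O19, with the phosphine reducing the hydroperoxide.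

Step 21
Reactants: 29 9α,14β,17β,19α-tetraol
Product: 30 9α,17β,19α-trihydroxy-14-ketone
Conditions: Dess–Martin periodinane, CH2Cl2, rt
Reagents that add atoms: none
Why: Dess–Martin oxidation can act only on the single secondary alcohol at C14, since the other three hydroxyls are tertiary and O6 is silylated, and its neutral medium spares the β-hydroxy ketone from retro-aldol cleavage.

Step 22
Reactants: 30 9α,17β,19α-trihydroxy-14-ketone
Product: 32 14-bromo-14-ene triol, via N-silyl hydrazone 31 (not isolated)
Conditions: TBSNHNHTBS, Sc(OTf)3 (1 mol%), CHCl3, 50 °C, evaporate; added to Br2, BTMG, CH2Cl2, 0 °C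
Reagents that add atoms: bromine, BrBr
Why: The same two-stage Barton vinyl bromide synthesis as in step 6, in which the hydrazone forms at the only carbonyl group, the proton can be lost only from C15 because C12 is quaternary, no alkene remains to consume bromine, and the tertiary alcohols are inert to both stages.

Step 23
Reactants: 32 14-bromo-14-ene triol
Product: 33 neoirietetraol 6-O-TBS ether
Conditions: Co(acac)2 (25 mol%), t-BuOOH (25 mol%), Et3SiH, 1,4-cyclohexadiene, n-PrOH, rt, Ar
Reagents that add atoms: none
Why: Hydrogen-atom-transfer hydrogenation of the alkenyl bromide as in step 7, in which H adds to C15 and the C14 α-bromo radical takes its second hydrogen along the axial α trajectory, anti to the vicinal axial C13 methyl group, leaving bromine equatorial and β (14S), which is also the more stable epimer.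

Step 24
Reactants: 33 neoirietetraol 6-O-TBS ether
Product: 34 neoirietetraol
Conditions: HF·pyridine, THF, 0 °C → rt
Reagents that add atoms: none
Why: Fluoride-induced silyl ether cleavage in a mildly acidic medium avoids alkoxide formation near the two secondary bromides and leaves the tertiary alcohols untouched.

Compound list

1 | (+)-borneol, (1R,2S,4R) | CC1(C)[C@H]2C[C@H](O)[C@]1(C)CC2 | starting material
2 | (+)-bornyl acetate | CC1(C)[C@H]2C[C@H](OC(C)=O)[C@]1(C)CC2 | intermediate
3 | 5-oxobornyl acetate (endo-2-acetoxybornan-5-one; ketone at C10) | CC1(C)[C@H]2C[C@H](OC(C)=O)[C@]1(C)CC2=O | intermediate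
4 | acetoxy δ-lactone, 6-acetoxy-5,8,8-trimethyl-2-oxabicyclo[3.2.1]octan-3-one (O inserted between C4 and C10 with retention) | CC1(C)[C@H]2C[C@H](OC(C)=O)[C@]1(C)CC(=O)O2 | intermediate
5 | hydroxy δ-lactone (deacetylated 4) | CC1(C)[C@H]2C[C@H](O)[C@]1(C)CC(=O)O2 | intermediate
6 | hydroxy γ-lactone, cis-fused 5-hydroxy-3a,4,4-trimethylhexahydrocyclopenta[b]furan-2-one, 4-OH cis to O6 and C9 | CC1(C)[C@H](O)C[C@H](O2)[C@]1(C)CC2=O | intermediate
7 | keto γ-lactone (C4 ketone) | CC1(C)C(=O)C[C@H](O2)[C@]1(C)CC2=O | intermediate
8 | (E)-N-TBS hydrazone of 7 | CC1(C)/C(=N/N[Si](C)(C)C(C)(C)C)C[C@H](O2)[C@]1(C)CC2=O | intermediate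
9 | bromoalkene γ-lactone, C4(Br)=C5 | CC1(C)C(Br)=C[C@H](O2)[C@]1(C)CC2=O | intermediate
10 | bromo γ-lactone, (4R), Br cis to O6 and C9 | CC1(C)[C@H](Br)C[C@H](O2)[C@]1(C)CC2=O | intermediate
11 | Mannich base, 9-(dimethylaminomethyl) lactone (C9 epimers) | CC1(C)[C@H](Br)C[C@H](O2)[C@]1(C)C(CN(C)C)C2=O | intermediate
12 | trimethylammonium iodide of 11 | CC1(C)[C@H](Br)C[C@H](O2)[C@]1(C)C(C[N+](C)(C)C)C2=O.[I-] | intermediate
13 | α-methylene bromo lactone (C9=C20) | CC1(C)[C@H](Br)C[C@H](O2)[C@]1(C)C(=C)C2=O | intermediate
14 | α-methylene lactol (anomers at C10) | CC1(C)[C@H](Br)C[C@H](O2)[C@]1(C)C(=C)C2O | intermediate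
15 | dienol, 2-(ring C)buta-1,3-diene with free 6-OH | CC1(C)[C@H](Br)C[C@H](O)[C@]1(C)C(=C)C=C | intermediate
16 | 2-(ring C)buta-1,3-diene 6-O-TBS ether | CC1(C)[C@H](Br)C[C@H](O[Si](C)(C)C(C)(C)C)[C@]1(C)C(=C)C=C | intermediate
17 | 2-methoxy-6-methylphenol | COc1cccc(C)c1O | starting material
18 | 2-methoxy-6-methyl-1,4-benzoquinone | COC1=CC(=O)C=C(C)C1=O | intermediate
19 | cis-fused methoxy ene-dione adduct, (12S,19R) | CC1(C)[C@H](Br)C[C@H](O[Si](C)(C)C(C)(C)C)[C@]1(C)C1=CC[C@]2(C)C(=O)C(OC)=CC(=O)[C@@H]2C1 | intermediate
20 | 15-methoxy-14,17-dione (C15 epimers) | CC1(C)[C@H](Br)C[C@H](O[Si](C)(C)C(C)(C)C)[C@]1(C)C1=CC[C@]2(C)C(=O)C(OC)CC(=O)[C@@H]2C1 | intermediate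
21 | 15-ene-14,17-dione, drawn cis-fused (C19 epimerisable, erased in step 15) | CC1(C)[C@H](Br)C[C@H](O[Si](C)(C)C(C)(C)C)[C@]1(C)C1=CC[C@]2(C)C(=O)C=CC(=O)[C@@H]2C1 | intermediate
22 | 17-triethylsilyloxy-15,17(19)-dien-14-one | CC1(C)[C@H](Br)C[C@H](O[Si](C)(C)C(C)(C)C)[C@]1(C)C1=CC[C@]2(C)C(=O)C=CC(O[Si](CC)(CC)CC)=C2C1 | intermediate
23 | 17-triethylsilyloxy-17(19)-en-14-one | CC1(C)[C@H](Br)C[C@H](O[Si](C)(C)C(C)(C)C)[C@]1(C)C1=CC[C@]2(C)C(=O)CCC(O[Si](CC)(CC)CC)=C2C1 | intermediate
24 | 14β-alcohol (14S) of the 17(19)-silyl enol ether | CC1(C)[C@H](Br)C[C@H](O[Si](C)(C)C(C)(C)C)[C@]1(C)C1=CC[C@]2(C)[C@@H](O)CCC(O[Si](CC)(CC)CC)=C2C1 | intermediate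
25 | 17,19-α-epoxide bearing 17-OTES | CC1(C)[C@H](Br)C[C@H](O[Si](C)(C)C(C)(C)C)[C@]1(C)C1=CC[C@]2(C)[C@@H](O)CC[C@]3(O[Si](CC)(CC)CC)O[C@]23C1 | intermediate
26 | 14β,19α-dihydroxy-17-ketone, trans-fused (19R) | CC1(C)[C@H](Br)C[C@H](O[Si](C)(C)C(C)(C)C)[C@]1(C)C1=CC[C@]2(C)[C@@H](O)CCC(=O)[C@@]2(O)C1 | intermediate
27 | 14β,17β,19α-triol (17R), 9-ene | CC1(C)[C@H](Br)C[C@H](O[Si](C)(C)C(C)(C)C)[C@]1(C)C1=CC[C@]2(C)[C@@H](O)CC[C@@](C)(O)[C@@]2(O)C1 | intermediate
28 | 9α-hydroperoxide of the triol | CC1(C)[C@H](Br)C[C@H](O[Si](C)(C)C(C)(C)C)[C@]1(C)[C@@]1(OO)CC[C@]2(C)[C@@H](O)CC[C@@](C)(O)[C@@]2(O)C1 | intermediate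
29 | 9α,14β,17β,19α-tetraol (9R) | CC1(C)[C@H](Br)C[C@H](O[Si](C)(C)C(C)(C)C)[C@]1(C)[C@@]1(O)CC[C@]2(C)[C@@H](O)CC[C@@](C)(O)[C@@]2(O)C1 | intermediate
30 | 9α,17β,19α-trihydroxy-14-ketone | CC1(C)[C@H](Br)C[C@H](O[Si](C)(C)C(C)(C)C)[C@]1(C)[C@@]1(O)CC[C@]2(C)C(=O)CC[C@@](C)(O)[C@@]2(O)C1 | intermediate
31 | (E)-N-TBS hydrazone of 30 | CC1(C)[C@H](Br)C[C@H](O[Si](C)(C)C(C)(C)C)[C@]1(C)[C@@]1(O)CC[C@]2(C)/C(=N/N[Si](C)(C)C(C)(C)C)CC[C@@](C)(O)[C@@]2(O)C1 | intermediate
32 | 14-bromo-14-ene triol | CC1(C)[C@H](Br)C[C@H](O[Si](C)(C)C(C)(C)C)[C@]1(C)[C@@]1(O)CC[C@]2(C)C(Br)=CC[C@@](C)(O)[C@@]2(O)C1 | intermediate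
33 | neoirietetraol 6-O-TBS ether (14S, Br equatorial) | CC1(C)[C@H](Br)C[C@H](O[Si](C)(C)C(C)(C)C)[C@]1(C)[C@@]1(O)CC[C@]2(C)[C@@H](Br)CC[C@@](C)(O)[C@@]2(O)C1 | intermediate
34 | neoirietetraol, (4R,6S,7R,9R,12S,14S,17R,19R) | CC1(C)[C@H](Br)C[C@H](O)[C@]1(C)[C@@]1(O)CC[C@]2(C)[C@@H](Br)CC[C@@](C)(O)[C@@]2(O)C1 | target

Total step count: 24. Longest linear sequence: 23 (steps 1–11 and 13–24).

Steps most likely to fail

Step 13. The chiral titanium complex may discriminate poorly between the two quinone faces, or it may turn over slowly because the bulky diene and the chelating product compete for the metal. The fallback gives up catalyst control and sets out from 16 and 18. The same cycloaddition is run with one equivalent of the achiral chelating acid SnCl4 (CH2Cl2, −78 °C), which keeps site selectivity and regiochemistry but uses both quinone faces. Because ring C is enantiopure, the two adducts are diastereomers and are separated by chromatography or crystallisation. The 12R,19S adduct F1 is set aside, and the route is rejoined at 19.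

Step 7. Hydrogen may be delivered to the wrong face of the C4 radical, which epimerises the bromide, or bromine may be lost by over-reduction. The fallback replaces the radical sequence by two polar inversions; it sets out from 6 and bypasses steps 5–7.
- A Mitsunobu reaction (4-nitrobenzoic acid, DIAD, PPh3, toluene) brings the carboxylate in from the open convex face and should give the inverted 4-nitrobenzoate F2.
- Catalytic K2CO3 in MeOH then releases the 4-epi alcohol F3.
- An Appel reaction (CBr4, P(n-Oct)3, toluene, 60 °C) displaces the oxyphosphonium group with a second inversion, and the route is rejoined at 10.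

Step 23. Hydrogen-atom transfer to the hindered bromoalkene next to quaternary C12 may be slow, and reductive loss of bromine may compete. The fallback sets out from 30 and avoids the bromoalkene altogether.
- KBH(s-Bu)3 (THF, −78 °C) attacks the ketone along the equatorial trajectory and should give the axial 14α-alcohol F4.
- An Appel reaction (CBr4, P(n-Oct)3, toluene, 60–70 °C) follows. Only this secondary alcohol can form a displaceable oxyphosphonium salt, so it is converted with inversion into the equatorial bromide, and the route is rejoined at 33.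

Further compounds

F1 | step 13 | 12R,19S cis-fused methoxy ene-dione adduct (other quinone face) | CC1(C)[C@H](Br)C[C@H](O[Si](C)(C)C(C)(C)C)[C@]1(C)C1=CC[C@@]2(C)C(=O)C(OC)=CC(=O)[C@H]2C1
F2 | step 7 | 4-epi 4-nitrobenzoate of the γ-lactone (ester trans to O6 and C9) | CC1(C)[C@@H](OC(=O)c2ccc(cc2)[N+](=O)[O-])C[C@H](O3)[C@]1(C)CC3=O
F3 | step 7 | 4-epi hydroxy γ-lactone (4-OH trans to O6 and C9) | CC1(C)[C@@H](O)C[C@H](O2)[C@]1(C)CC2=O
F4 | step 23 | 9α,14α,17β,19α-tetraol 6-O-TBS ether (axial 14-OH) | CC1(C)[C@H](Br)C[C@H](O[Si](C)(C)C(C)(C)C)[C@]1(C)[C@@]1(O)CC[C@]2(C)[C@H](O)CC[C@@](C)(O)[C@@]2(O)C1
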